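The route rests on cutting the bond between the benzylic CH2 of the vanillyl ring (ring A) and C3 of the γ-butyrolactone. The key step is a one-flask three-component coupling. The 2-lithio-1,3-dithiane of an enantiopure dihydrobenzofuran aldehyde adds to C4 of (5R)-5-menthyloxyfuran-2(5H)-one, and the resulting C2–C3 lithium enolate is benzylated at C3 by O-benzylvanillyl bromide. This exploits the trans-vicinal C3/C4 dibenzyl pattern flanking the lactone carbonyl. A temporary acetal stereocentre at C5, absent from the target, relays its configuration to C4 and then to C3. The precursor is therefore an unsaturated acetal-lactone. Menthyloxy, silyl, dithiane and benzyl groups are removed in two closing steps.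

Key step: step 9

Assumption: in the 1,5-insertion of 2-(benzyloxy)aryl diazoacetates, Rh2(PTTL)4 catalysts are taken to give 2R from the (S)-ligand, so the (R)-ligand complex is used to obtain 2S.

Numbering used:
- Lactone: O1, C2 (C=O), C3, C4, C5.
- Dihydrobenzofuran: O1, C2, C3, C3a to C7a.
- Ring A is the arene of the C3 benzyl group, ring B the fused arene, and ring C the 2-aryl group.

Step 1
Reactants: 1 4-(benzyloxy)-3-methoxybenzyl alcohol
Product: 2 4-(benzyloxy)-3-methoxybenzyl bromide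
Conditions: PBr3 (0.4 equiv), Et2O, 0 °C
Reagents that add atoms: phosphorus tribromide, BrP(Br)Br
Why: Bromination of an alcohol with PBr3 proceeds by SN2 displacement of the phosphite ester at an electron-rich primary benzylic carbon, and the aryl benzyl ether is inert to it.

Step 2
Reactants: 3 5-iodovanillin; 2 4-(benzyloxy)-3-methoxybenzyl bromide
Product: 4 4-{[4-(benzyloxy)-3-methoxybenzyl]oxy}-3-iodo-5-methoxybenzaldehyde
Conditions: K2CO3, DMF, rt
Reagents that add atoms: none
Why: In this Williamson ether synthesis the acidic phenoxide of 3 is alkylated by the reactive benzylic bromide, while aldehyde and aryl iodide are untouched by carbonate.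

Step 3
Reactants: 4 4-{[4-(benzyloxy)-3-methoxybenzyl]oxy}-3-iodo-5-methoxybenzaldehyde
Product: 5 2-{[4-(benzyloxy)-3-methoxybenzyl]oxy}-5-(dimethoxymethyl)-1-iodo-3-methoxybenzene
Conditions: HC(OMe)3, PPTS (cat.), MeOH, 40 °C
Reagents that add atoms: trimethyl orthoformate, COC(OC)OC
Why: Orthoformate-driven acetalisation masks the aldehyde, which could otherwise trap the rhodium carbenoid of step 5 as a carbonyl ylide, and PPTS is too weak an acid to ionise the benzylic aryl ether.

Step 4
Reactants: 5 2-{[4-(benzyloxy)-3-methoxybenzyl]oxy}-5-(dimethoxymethyl)-1-iodo-3-methoxybenzene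
Product: 6 ethyl 2-diazo-2-[2-{[4-(benzyloxy)-3-methoxybenzyl]oxy}-5-(dimethoxymethyl)-3-methoxyphenyl]acetate
Conditions: N2CHCO2Et, Pd(PPh3)4 (5 mol %), Ag2CO3 (0.5 equiv), Et3N, toluene, rt
Reagents that add atoms: ethyl diazoacetate, CCOC(=O)C=[N+]=[N-]
Why: In this palladium-catalysed deprotonative cross-coupling of an aryl iodide with ethyl diazoacetate, oxidative addition to zerovalent palladium, silver-assisted palladation of the diazo carbon and reductive elimination at room temperature should keep the diazo group intact.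

Step 5
Reactants: 6 ethyl 2-diazo-2-[2-{[4-(benzyloxy)-3-methoxybenzyl]oxy}-5-(dimethoxymethyl)-3-methoxyphenyl]acetate
Product: 8 ethyl (2S,3S)-trans-2-[4-(benzyloxy)-3-methoxyphenyl]-5-(dimethoxymethyl)-7-methoxy-2,3-dihydrobenzofuran-3-carboxylate, via cis ester 7 (not isolated)
Conditions: Rh2(R-PTTL)4 (1 mol %; PTTL = N-phthaloyl-tert-leucinate), toluene, −60 °C; then NaOEt (cat.), EtOH, 0 °C to rt
Reagents that add atoms: none
Why: Enantioselective intramolecular 1,5 C–H insertion of the donor/acceptor rhodium carbenoid into the doubly activated OCH2Ar group sets C2 as S under control of the chiral carboxylate ligands and gives the kinetic cis ester, whose C3 is then equilibrated through the ester enolate in protic medium to the less crowded trans isomer.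

Step 6
Reactants: 8 ethyl (2S,3S)-trans-2-[4-(benzyloxy)-3-methoxyphenyl]-5-(dimethoxymethyl)-7-methoxy-2,3-dihydrobenzofuran-3-carboxylate
Product: 9 ethyl (2S,3S)-2-[4-(benzyloxy)-3-methoxyphenyl]-5-(1,3-dithian-2-yl)-7-methoxy-2,3-dihydrobenzofuran-3-carboxylate
Conditions: HS(CH2)3SH, BF3·OEt2 (0.3 equiv), CH2Cl2, −20 °C
Reagents that add atoms: propane-1,3-dithiol, SCCCS
Why: Lewis acid-catalysed transthioacetalisation runs through the aryl-stabilised oxocarbenium ion of the acetal, whereas the neighbouring ester disfavours ionisation of the ring C2–O bond, so the heterocycle and both stereocentres should persist.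

Step 7
Reactants: 9 ethyl (2S,3S)-2-[4-(benzyloxy)-3-methoxyphenyl]-5-(1,3-dithian-2-yl)-7-methoxy-2,3-dihydrobenzofuran-3-carboxylate
Product: 10 {(2S,3R)-2-[4-(benzyloxy)-3-methoxyphenyl]-5-(1,3-dithian-2-yl)-7-methoxy-2,3-dihydrobenzofuran-3-yl}methanol
Conditions: LiAlH4, THF, 0 °C; aqueous work-up
Reagents that add atoms: none
Why: Hydride reduction of the ester is faster than its enolisation at 0 °C, so C3 keeps its configuration (the descriptor changes only through priorities), and dithiane and benzyl ethers are inert.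

Step 8
Reactants: 10 {(2S,3R)-2-[4-(benzyloxy)-3-methoxyphenyl]-5-(1,3-dithian-2-yl)-7-methoxy-2,3-dihydrobenzofuran-3-yl}methanol
Product: 11 tert-butyldimethylsilyl ether of 10
Conditions: TBSCl, imidazole, DMF, rt
Reagents that add atoms: tert-butyldimethylsilyl chloride, CC(C)(C)[Si](C)(C)Cl
Why: Imidazole-promoted silylation masks the only hydroxyl group, so that the base of step 9 is consumed by the dithiane C–H alone.

Step 9
Reactants: 11 tert-butyldimethylsilyl ether of 10; 12 (5R)-5-[(1R,2S,5R)-menthyloxy]furan-2(5H)-one; 2 4-(benzyloxy)-3-methoxybenzyl bromide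
Product: 15 (3R,4R,5R)-3-[4-(benzyloxy)-3-methoxybenzyl]-4-{2-[(2S,3R)-2-(4-benzyloxy-3-methoxyphenyl)-3-(tert-butyldimethylsilyloxymethyl)-7-methoxy-2,3-dihydrobenzofuran-5-yl]-1,3-dithian-2-yl}-5-[(1R,2S,5R)-menthyloxy]dihydrofuran-2(3H)-one, via lithiated dithiane 13 (not isolated), via lithium enolate 14 (not isolated)
Conditions: n-BuLi (1.05 equiv), THF, −78 to −30 °C; 12, −78 °C; then 2, DMPU, −78 to 0 °C
Reagents that add atoms: n-butyllithium, [Li]CCCC (lithium of 13 and 14 only)
Why: n-BuLi removes the aryl- and sulfur-stabilised dithiane C–H of 11, the soft carbanion 13 adds 1,4 to C4 of butenolide 12, and the lithium enolate 14 is then C-benzylated at C3 by bromide 2 in an SN2 step that forms the ring A CH2–C3 bond. The closest known reaction type is the tandem conjugate addition–enolate alkylation of lithiated aryl dithioacetals on 5-alkoxyfuran-2(5H)-ones, as used for dibenzylbutyrolactone lignans. No ring is closed. C4 is set by the C5 menthyloxy group, which shields one face of the flat butenolide so that 13 enters anti to it, and C3 is set by the bulky new C4 substituent, which sends 2 to the opposite face and should give the all-trans (3R,4R,5R) lactone. The step needs 1,4- over 1,2-addition, secured by the delocalised and hindered dithiane anion, C-monoalkylation, secured by the soft benzylic bromide, DMPU and the crowded tertiary C3 of the product, and selective lithiation, secured by the much higher acidity of the dithiane C–H compared with the benzylic ether positions. The remote dihydrobenzofuran stereocentres play no part, so any minor enantiomer carried over from step 5 should end as a separable diastereomer of 15.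

Step 10
Reactants: 15 three-component adduct
Product: 18 (3R,4R)-3-[4-(benzyloxy)-3-methoxybenzyl]-4-{2-[(2S,3R)-2-(4-benzyloxy-3-methoxyphenyl)-3-(hydroxymethyl)-7-methoxy-2,3-dihydrobenzofuran-5-yl]-1,3-dithian-2-yl}dihydrofuran-2(3H)-one, via aldehyde carboxylate 16 (not isolated), via hydroxy carboxylate 17 (not isolated)
Conditions: KOH, NaBH4, EtOH–THF–H2O, 0 °C to rt; then 2 M HCl, rt
Reagents that add atoms: potassium hydroxide, [K+].[OH-] (potassium and one carboxylate oxygen of 16 and 17; that oxygen can remain in the lactone of 18)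
Why: Saponification of the pseudo-ester expels menthoxide and unveils the C5 aldehyde, which the NaBH4 already present reduces before C4 can enolise, and acidification then closes the γ-lactone by acyl substitution and hydrolyses the primary silyl ether while both phenols stay benzylated.

Step 11
Reactants: 18 dithiane lactone alcohol
Product: 19 lappaol A
Conditions: Raney Ni (W-2, washed neutral), EtOH–THF, reflux
Reagents that add atoms: none
Why: Raney nickel hydrogenolysis should cleave both C–S bonds of the benzylic dithiane and the two aryl benzyl ethers in one operation without touching any of the four stereocentres.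

Compound list
1 | 4-(benzyloxy)-3-methoxybenzyl alcohol | COc1cc(CO)ccc1OCc1ccccc1 | starting material
2 | 4-(benzyloxy)-3-methoxybenzyl bromide | COc1cc(CBr)ccc1OCc1ccccc1 | intermediate
3 | 5-iodovanillin (4-hydroxy-3-iodo-5-methoxybenzaldehyde) | COc1cc(C=O)cc(I)c1O | starting material
4 | 4-{[4-(benzyloxy)-3-methoxybenzyl]oxy}-3-iodo-5-methoxybenzaldehyde | COc1cc(C=O)cc(I)c1OCc1ccc(OCc2ccccc2)c(OC)c1 | intermediate
5 | 2-{[4-(benzyloxy)-3-methoxybenzyl]oxy}-5-(dimethoxymethyl)-1-iodo-3-methoxybenzene | COc1cc(C(OC)OC)cc(I)c1OCc1ccc(OCc2ccccc2)c(OC)c1 | intermediate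
6 | ethyl 2-diazo-2-[2-{[4-(benzyloxy)-3-methoxybenzyl]oxy}-5-(dimethoxymethyl)-3-methoxyphenyl]acetate | CCOC(=O)C(=[N+]=[N-])c1cc(C(OC)OC)cc(OC)c1OCc1ccc(OCc2ccccc2)c(OC)c1 | intermediate
7 | ethyl (2S,3R)-cis-2-[4-(benzyloxy)-3-methoxyphenyl]-5-(dimethoxymethyl)-7-methoxy-2,3-dihydrobenzofuran-3-carboxylate | COC(OC)c1cc(OC)c2c(c1)[C@@H](C(=O)OCC)[C@@H](c1ccc(OCc3ccccc3)c(OC)c1)O2 | intermediate
8 | ethyl (2S,3S)-trans-2-[4-(benzyloxy)-3-methoxyphenyl]-5-(dimethoxymethyl)-7-methoxy-2,3-dihydrobenzofuran-3-carboxylate | COC(OC)c1cc(OC)c2c(c1)[C@H](C(=O)OCC)[C@@H](c1ccc(OCc3ccccc3)c(OC)c1)O2 | intermediate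
9 | ethyl (2S,3S)-2-[4-(benzyloxy)-3-methoxyphenyl]-5-(1,3-dithian-2-yl)-7-methoxy-2,3-dihydrobenzofuran-3-carboxylate | C1CSC(SC1)c1cc(OC)c2c(c1)[C@H](C(=O)OCC)[C@@H](c1ccc(OCc3ccccc3)c(OC)c1)O2 | intermediate
10 | {(2S,3R)-2-[4-(benzyloxy)-3-methoxyphenyl]-5-(1,3-dithian-2-yl)-7-methoxy-2,3-dihydrobenzofuran-3-yl}methanol | C1CSC(SC1)c1cc(OC)c2c(c1)[C@H](CO)[C@@H](c1ccc(OCc3ccccc3)c(OC)c1)O2 | intermediate
11 | tert-butyldimethylsilyl ether of 10, (2S,3R) | C1CSC(SC1)c1cc(OC)c2c(c1)[C@H](CO[Si](C)(C)C(C)(C)C)[C@@H](c1ccc(OCc3ccccc3)c(OC)c1)O2 | intermediate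
12 | (5R)-5-[(1R,2S,5R)-menthyloxy]furan-2(5H)-one | CC(C)[C@@H]1CC[C@@H](C)C[C@H]1O[C@@H]1OC(=O)C=C1 | starting material
13 | 2-lithio-1,3-dithiane derived from 11 | [Li]C1(SCCCS1)c1cc(OC)c2c(c1)[C@H](CO[Si](C)(C)C(C)(C)C)[C@@H](c1ccc(OCc3ccccc3)c(OC)c1)O2 | intermediate
14 | lithium enolate of the (4R,5R) conjugate adduct of 13 and 12 | [Li]OC1=C[C@@H](C2(SCCCS2)c2cc(OC)c3c(c2)[C@H](CO[Si](C)(C)C(C)(C)C)[C@@H](c2ccc(OCc4ccccc4)c(OC)c2)O3)[C@H](O[C@@H]2C[C@H](C)CC[C@H]2C(C)C)O1 | intermediate
15 | (3R,4R,5R) three-component adduct: 3-[4-(benzyloxy)-3-methoxybenzyl], 4-(2-aryl-1,3-dithian-2-yl), 5-menthyloxy dihydrofuran-2(3H)-one (aryl = dihydrobenzofuran-5-yl unit of 11) | COc1cc(C[C@H]2C(=O)O[C@@H](O[C@@H]3C[C@H](C)CC[C@H]3C(C)C)[C@@H]2C4(SCCCS4)c5cc(OC)c6c(c5)[C@H](CO[Si](C)(C)C(C)(C)C)[C@@H](c7ccc(OCc8ccccc8)c(OC)c7)O6)ccc1OCc9ccccc9 | intermediate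
16 | potassium (2R,3R)-2-[4-(benzyloxy)-3-methoxybenzyl]-3-(2-aryl-1,3-dithian-2-yl)-4-oxobutanoate (aryl as in 11) | COc1cc(C[C@@H](C(=O)[O-])[C@H](C=O)C2(SCCCS2)c2cc(OC)c3c(c2)[C@H](CO[Si](C)(C)C(C)(C)C)[C@@H](c2ccc(OCc4ccccc4)c(OC)c2)O3)ccc1OCc1ccccc1.[K+] | intermediate
17 | potassium (2R,3R)-2-[4-(benzyloxy)-3-methoxybenzyl]-3-(2-aryl-1,3-dithian-2-yl)-4-hydroxybutanoate (aryl as in 11) | COc1cc(C[C@@H](C(=O)[O-])[C@H](CO)C2(SCCCS2)c2cc(OC)c3c(c2)[C@H](CO[Si](C)(C)C(C)(C)C)[C@@H](c2ccc(OCc4ccccc4)c(OC)c2)O3)ccc1OCc1ccccc1.[K+] | intermediate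
18 | (3R,4R)-3-[4-(benzyloxy)-3-methoxybenzyl]-4-{2-[(2S,3R)-2-(4-benzyloxy-3-methoxyphenyl)-3-(hydroxymethyl)-7-methoxy-2,3-dihydrobenzofuran-5-yl]-1,3-dithian-2-yl}dihydrofuran-2(3H)-one | COc1cc(C[C@H]2C(=O)OC[C@@H]2C3(SCCCS3)c4cc(OC)c5c(c4)[C@H](CO)[C@@H](c6ccc(OCc7ccccc7)c(OC)c6)O5)ccc1OCc8ccccc8 | intermediate
19 | lappaol A: (3R,4R)-3-(4-hydroxy-3-methoxybenzyl)-4-{[(2S,3R)-2-(4-hydroxy-3-methoxyphenyl)-3-(hydroxymethyl)-7-methoxy-2,3-dihydrobenzofuran-5-yl]methyl}dihydrofuran-2(3H)-one | COc1cc(C[C@H]2C(=O)OC[C@@H]2Cc2cc(OC)c3c(c2)[C@H](CO)[C@@H](c2ccc(O)c(OC)c2)O3)ccc1O | target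

Total step count: 11. Longest linear sequence: 11 steps (1, 2, 4, 5, 6, 8, 9, 10, 11, 15, 18, 19). Bromide 2 is used twice, in step 2 for ring C with C2 and in step 9 for ring A.

Steps most likely to fail

Risk at step 9:
- What may go wrong: benzylation of the crowded enolate may be too slow. Proton exchange, retro-Michael loss of the dithiane anion on warming, or deprotonation of the acetal C–H of 12 by the carbanion could then compete.
- Fallback: it sets out from 11 and 12 and separates the two bond formations, moving the benzylation to a less hindered enolate without a C5 substituent.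
  - The conjugate addition is quenched with NH4Cl to give the (4R,5R)-4-(2-aryl-1,3-dithian-2-yl)-5-menthyloxy lactone F1.
  - KOH/NaBH4 followed by brief acidification with citric acid, which keeps the silyl ether, gives the (4R)-4-(2-aryl-1,3-dithian-2-yl)dihydrofuran-2(3H)-one F2.
  - LiHMDS in THF–DMPU at −78 °C and bromide 2 should alkylate anti to the C4 group and give the trans-(3R,4R) silyl ether F3.
  - Aqueous HCl in MeOH removes the silyl group, and the route is rejoined at 18.

Risk at step 4: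
- What may go wrong: oxidative addition next to the ortho benzylic ether on an electron-rich ring may be slow. The palladium-bound diazo unit may also lose dinitrogen and divert into carbene coupling.
- Fallback: it sets out from 5 and builds the diazo group after the C–C bond.
  - Negishi-type coupling with the Reformatsky reagent BrZnCH2CO2Et under Pd(dba)2 and XPhos gives the ethyl arylacetate F4.
  - Regitz diazo transfer with 4-acetamidobenzenesulfonyl azide and DBU in MeCN returns to the route at 6.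

Risk at step 11:
- What may go wrong: the benzylic C2–O bond of the dihydrobenzofuran may open by hydrogenolysis, or debenzylation may stay incomplete on sulfur-laden nickel.
- Fallback: it sets out from 18 and splits the task into a radical and a mild catalytic stage.
  - Bu3SnH and AIBN in refluxing toluene remove the dithiane through benzylic radicals and give O,O'-dibenzyl lappaol A F5.
  - H2 (1 atm) over Pd/C in EtOAc–EtOH at rt, stopped after uptake of two equivalents, cleaves the two aryl benzyl ethers and arrives at 19.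

Further compounds
F1 | step 9 | (4R,5R)-4-(2-aryl-1,3-dithian-2-yl)-5-[(1R,2S,5R)-menthyloxy]dihydrofuran-2(3H)-one (aryl as in 11) | O=C1C[C@@H](C2(SCCCS2)c2cc(OC)c3c(c2)[C@H](CO[Si](C)(C)C(C)(C)C)[C@@H](c2ccc(OCc4ccccc4)c(OC)c2)O3)[C@H](O[C@@H]2C[C@H](C)CC[C@H]2C(C)C)O1
F2 | step 9 | (4R)-4-(2-aryl-1,3-dithian-2-yl)dihydrofuran-2(3H)-one (aryl as in 11) | O=C1C[C@@H](C2(SCCCS2)c2cc(OC)c3c(c2)[C@H](CO[Si](C)(C)C(C)(C)C)[C@@H](c2ccc(OCc4ccccc4)c(OC)c2)O3)CO1
F3 | step 9 | tert-butyldimethylsilyl ether of 18, (3R,4R) | COc1cc(C[C@H]2C(=O)OC[C@@H]2C2(SCCCS2)c2cc(OC)c3c(c2)[C@H](CO[Si](C)(C)C(C)(C)C)[C@@H](c2ccc(OCc4ccccc4)c(OC)c2)O3)ccc1OCc1ccccc1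
F4 | step 4 | ethyl 2-[2-{[4-(benzyloxy)-3-methoxybenzyl]oxy}-5-(dimethoxymethyl)-3-methoxyphenyl]acetate | CCOC(=O)Cc1cc(C(OC)OC)cc(OC)c1OCc1ccc(OCc2ccccc2)c(OC)c1
F5 | step 11 | O,O'-dibenzyl lappaol A | COc1cc(C[C@H]2C(=O)OC[C@@H]2Cc2cc(OC)c3c(c2)[C@H](CO)[C@@H](c2ccc(OCc4ccccc4)c(OC)c2)O3)ccc1OCc1ccccc1
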